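**Retrosynthetic overview**
1. Target 14 ⇒ 5-methoxy-2-(pentadec-6-enyl)chromone 12, by O-demethylation and saturation of the C6'=C7' alkene.
2. 12 ⇒ dec-1-ene 10 + aryl vinyl ketone 9 in one ring-rearrangement/cross-metathesis cascade. It closes the pyranone at C2=C3, opens a temporary cycloheptene, and makes the side-chain bond C6'–C7' (as C=C).
3. Enabling feature: pyranone C2 and side-chain C6' are separated by exactly five CH2 groups (C1'–C5'). They can therefore be the two sp2 carbons of a cyclohept-1-enyl ether on O1, and an acryloyl group on C4a supplies C3 and C4.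
4. 9 ⇒ 3-methoxyphenol 4 + cycloheptanone 1 (as enol triflate 3, C–O coupling) + acrolein 6 (lithiation between the two oxygens, then oxidation).
5. Ring order: the benzene ring is bought, the cycloheptene is carried as a temporary ring, and the 4-pyranone forms last, in step 5, as the cycloheptene disappears.

Key step: step 5

Assumption: the E/Z composition of the alkene made in step 5 does not matter because step 6 saturates it, so 12 is drawn as the E isomer. Chromone numbering is O1, C2, C3, C4, C4a, C5–C8, C8a, and the side chain is C1'–C15'.

Step 1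
Reactants: 1 cycloheptanone
Product: 3 cyclohept-1-en-1-yl trifluoromethanesulfonate, via lithium cyclohept-1-en-1-olate 2 (not isolated)
Conditions: LiHMDS (1.0 M in THF, 1.1 equiv), THF, −78 °C; then PhNTf2, −78 °C → rt; H2O work-up
Reagents that add atoms: N-phenylbis(trifluoromethanesulfonimide), O=S(=O)(C(F)(F)F)N(c1ccccc1)S(=O)(=O)C(F)(F)F
Why: Enol triflate formation by enolate O-sulfonylation; the symmetrical ketone gives a single lithium enolate, which the N-triflimide traps on oxygen.

Step 2
Reactants: 3 cyclohept-1-en-1-yl trifluoromethanesulfonate; 4 3-methoxyphenol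
Product: 5 1-(cyclohept-1-en-1-yloxy)-3-methoxybenzene
Conditions: 4 pre-stirred with NaOtBu (1.0 equiv relative to 4); Pd2(dba)3 (2.5 mol %), 2-(di-tert-butylphosphino)biphenyl (6 mol %), PhMe, 100 °C
Reagents that add atoms: none
Why: Palladium-catalysed C–O cross-coupling (Buchwald–Hartwig-type etherification) of a cyclic enol triflate with a preformed sodium phenoxide has close precedent for cycloalkenyl aryl ethers, and the bulky biaryl phosphine promotes C–O reductive elimination.

Step 3
Reactants: 5 1-(cyclohept-1-en-1-yloxy)-3-methoxybenzene; 6 acrolein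
Product: 8 (±)-1-[2-(cyclohept-1-en-1-yloxy)-6-methoxyphenyl]prop-2-en-1-ol, via 2-(cyclohept-1-en-1-yloxy)-6-methoxyphenyllithium 7 (not isolated)
Conditions: n-BuLi (1.1 equiv), THF, 0 °C → rt; then 6, −78 °C; H2O quench
Reagents that add atoms: none
Why: Directed ortho-metalation then 1,2-addition; the ring CH flanked by both oxygens is the most acidic and doubly coordinated site, as in 1,3-dialkoxybenzenes, the aryllithium adds to the aldehyde carbon at low temperature, and the new carbinol stereocentre forms racemic and is erased in step 4.

Step 4
Reactants: 8 (±)-1-[2-(cyclohept-1-en-1-yloxy)-6-methoxyphenyl]prop-2-en-1-ol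
Product: 9 1-[2-(cyclohept-1-en-1-yloxy)-6-methoxyphenyl]prop-2-en-1-one
Conditions: activated MnO2 (excess), CH2Cl2, rt; filtration, used promptly
Reagents that add atoms: none
Why: Allylic/benzylic alcohol oxidation with MnO2 runs under neutral conditions that should spare the acid-sensitive aryl enol ether and the polymerisable vinyl ketone.

Step 5
Reactants: 9 1-[2-(cyclohept-1-en-1-yloxy)-6-methoxyphenyl]prop-2-en-1-one; 10 dec-1-ene
Product: 12 5-methoxy-2-[(6E)-pentadec-6-en-1-yl]-4H-chromen-4-one (E/Z mixture), via 2-(hept-6-en-1-yl)-5-methoxy-4H-chromen-4-one 11 (not isolated)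
Conditions: (SIMes)Cl2Ru(=CH-C6H4-2-OiPr) (2 × 5 mol %), 10 (5 equiv, in portions), 1,4-benzoquinone (10 mol %), PhMe (0.02 M), 80 °C, Ar sparge
Reagents that add atoms: none
Why: Proposed new method: in this ring-rearrangement/cross-metathesis cascade the Ru methylidene takes up the vinyl ketone of 9 as an acyl-substituted carbene, the carbene adds across the cycloheptenyl ether C=C through a ruthenacyclobutane that joins the ketone α-carbon (C3) to the oxygen-bearing ring carbon (C2), and cycloreversion gives the pyranone C2=C3 bond while the seven-membered ring unzips to a Ru alkylidene on the former ring CH (C6'). That alkylidene, or its methylidene-capped resting form 11, then exchanges with 10 to form C6'=C7' and ethene, which returns the Ru methylidene to the cycle. The closest known reaction types are ring-rearrangement metathesis of cycloheptenes bearing olefinic side arms, ring-closing metathesis of aryl vinyl ethers to 4H-chromenes, ring-closing metathesis of acryloyl groups onto hindered alkenes, and ring-opening cross metathesis of trisubstituted cycloalkenes with vinyl ketones; the new element is their merger on an aryl cycloalkenyl ether to close a chromone. The only ring closed is the six-membered 4-pyranone, closed at carbon (C2=C3) by ring-closing metathesis rather than at oxygen, and no stereocentre is made (the alkene geometry is erased in step 6). The regiochemistry of ring opening is fixed by the four-atom link C4–C4a–C8a–O1 between the two alkenes, which allows only the six-ring-forming metallacycle and so leaves Ru on the CH carbon and not on the oxygen-bearing carbon. All exchanges before ring closure are reversible, whereas the push–pull C2=C3 bond of the aromatic pyranone should be inert to the catalyst, so material that first cross-couples at the enone should funnel back; excess 10 and ethene removal bias the type I/type I exchange toward the cross product, and benzoquinone suppresses Ru–H chain isomerisation.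

Step 6
Reactants: 12 5-methoxy-2-[(6E)-pentadec-6-en-1-yl]-4H-chromen-4-one (E/Z mixture)
Product: 13 5-methoxy-2-pentadecyl-4H-chromen-4-one
Conditions: H2 (1 atm), 5 % Pd/C, EtOAc, rt, stopped after one equivalent of H2
Reagents that add atoms: none
Why: In heterogeneous catalytic hydrogenation the isolated 1,2-disubstituted alkene should be saturated much faster than the trisubstituted vinylogous-ester C2=C3 bond of the chromone.

Step 7
Reactants: 13 5-methoxy-2-pentadecyl-4H-chromen-4-one
Product: 14 5-hydroxy-2-pentadecyl-4H-chromen-4-one
Conditions: BCl3 (1 M in CH2Cl2, 1.5 equiv), CH2Cl2, −78 → 0 °C; H2O work-up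
Reagents that add atoms: none
Why: Lewis-acid aryl methyl ether cleavage is assisted by chelation of boron between C4=O and the peri 5-methoxy oxygen, and neither the chromone nor the alkyl chain should react.

**Compound list**
1 | cycloheptanone | O=C1CCCCCC1 | starting material
2 | lithium cyclohept-1-en-1-olate | [Li]OC1=CCCCCC1 | intermediate (not isolated)
3 | cyclohept-1-en-1-yl trifluoromethanesulfonate | O=S(=O)(OC1=CCCCCC1)C(F)(F)F | intermediate
4 | 3-methoxyphenol | COc1cccc(O)c1 | starting material
5 | 1-(cyclohept-1-en-1-yloxy)-3-methoxybenzene | COc1cccc(OC2=CCCCCC2)c1 | intermediate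
6 | acrolein (prop-2-enal) | C=CC=O | starting material
7 | 2-(cyclohept-1-en-1-yloxy)-6-methoxyphenyllithium | [Li]c1c(OC)cccc1OC1=CCCCCC1 | intermediate (not isolated)
8 | (±)-1-[2-(cyclohept-1-en-1-yloxy)-6-methoxyphenyl]prop-2-en-1-ol (racemic) | C=CC(O)c1c(OC)cccc1OC1=CCCCCC1 | intermediate
9 | 1-[2-(cyclohept-1-en-1-yloxy)-6-methoxyphenyl]prop-2-en-1-one | C=CC(=O)c1c(OC)cccc1OC1=CCCCCC1 | intermediate
10 | dec-1-ene | C=CCCCCCCCC | starting material
11 | 2-(hept-6-en-1-yl)-5-methoxy-4H-chromen-4-one | C=CCCCCCc1cc(=O)c2c(OC)cccc2o1 | intermediate (not isolated)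
12 | 5-methoxy-2-[(6E)-pentadec-6-en-1-yl]-4H-chromen-4-one (E/Z mixture, drawn E) | CCCCCCCC/C=C/CCCCCc1cc(=O)c2c(OC)cccc2o1 | intermediate
13 | 5-methoxy-2-pentadecyl-4H-chromen-4-one | CCCCCCCCCCCCCCCc1cc(=O)c2c(OC)cccc2o1 | intermediate
14 | 5-hydroxy-2-pentadecyl-4H-chromen-4-one | CCCCCCCCCCCCCCCc1cc(=O)c2c(O)cccc2o1 | target

**Total step count:** 7. **Longest linear sequence:** 7 steps (1 → 3 → 5 → 8 → 9 → 12 → 13 → 14).

**Steps most likely to fail**

Step 5 (proposed new method). Three processes could stall the cascade:
- Premature cross metathesis at the vinyl ketone could outrun ring closure.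
- The trisubstituted, oxygen-substituted ring alkene could engage too slowly.
- The catalyst could be lost to a heteroatom-stabilised carbene.

The fallback uses known chemistry only. It sets out from dec-1-ene 10 and comes back at 12. Commercial 1-(2-hydroxy-6-methoxyphenyl)ethan-1-one F1 is esterified with commercial oct-7-enoic acid F2 (EDC, DMAP, CH2Cl2) to 2-acetyl-3-methoxyphenyl oct-7-enoate F3. Baker–Venkataraman rearrangement (KOtBu, THF) gives 1-(2-hydroxy-6-methoxyphenyl)dec-9-ene-1,3-dione F4. Cyclodehydration (p-TsOH, PhMe, 80 °C) gives 11, which is isolated in this variant. Ordinary cross metathesis of the two unhindered terminal alkenes 11 and 10 (10 in excess, same Ru catalyst, CH2Cl2, 40 °C) then forms the same C6'=C7' bond and delivers 12.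

Step 2. Base-induced S–O cleavage or elimination of the enol triflate, or slow C–O reductive elimination, could erode the coupling. The fallback inverts the polarity of the alkenyl partner. It sets out from 3 and comes back at 5. Miyaura borylation of 3 (B2pin2, PdCl2(PPh3)2, PPh3, KOPh, PhMe, 50 °C) gives 2-(cyclohept-1-en-1-yl)-4,4,5,5-tetramethyl-1,3,2-dioxaborolane F5. Chan–Lam oxidative coupling of F5 with 4 (Cu(OAc)2, Et3N, 4 Å MS, CH2Cl2, air, rt) gives 5 without strong base.

Step 4. Oxidation of the twisted, doubly ortho-substituted carbinol could be slow, and the free vinyl ketone could polymerise or undergo conjugate addition during isolation. The fallback avoids the alcohol and carries the enone in masked form. It sets out from aryllithium 7 and comes back at 9. Addition of 7 to 3-chloro-N-methoxy-N-methylpropanamide F6 (THF, −78 °C, Weinreb ketone synthesis) gives the storable 3-chloro-1-[2-(cyclohept-1-en-1-yloxy)-6-methoxyphenyl]propan-1-one F7. Treatment of F7 with Et3N (CH2Cl2, 0 °C) just before step 5 eliminates chloride and releases 9.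

**Further compounds**
F1 | step 5 | 1-(2-hydroxy-6-methoxyphenyl)ethan-1-one | CC(=O)c1c(O)cccc1OC
F2 | step 5 | oct-7-enoic acid | C=CCCCCCC(=O)O
F3 | step 5 | 2-acetyl-3-methoxyphenyl oct-7-enoate | C=CCCCCCC(=O)Oc1cccc(OC)c1C(C)=O
F4 | step 5 | 1-(2-hydroxy-6-methoxyphenyl)dec-9-ene-1,3-dione | C=CCCCCCC(=O)CC(=O)c1c(O)cccc1OC
F5 | step 2 | 2-(cyclohept-1-en-1-yl)-4,4,5,5-tetramethyl-1,3,2-dioxaborolane | CC1(C)OB(OC1(C)C)C1=CCCCCC1
F6 | step 4 | 3-chloro-N-methoxy-N-methylpropanamide | CON(C)C(=O)CCCl
F7 | step 4 | 3-chloro-1-[2-(cyclohept-1-en-1-yloxy)-6-methoxyphenyl]propan-1-one | O=C(CCCl)c1c(OC)cccc1OC1=CCCCCC1
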